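The data were generated by integration for an exercise, and the scatter is random.

| flask | starting material | transfer agent | solid reagent | initiator | remark | time |
|---|---|---|---|---|---|---|
| red | 0.95 M | 0.95 M | 1.04 M | 95 mM | the very flask that is asked about, followed so far |  |
| amber | 1.4 M | 0.95 M | 1.04 M | 95 mM | run made earlier |  |
| flask | 0.95 M | 0.950 M | 1.04 M | 95 mM |  | 2.5 min |

- red (time / s: target / %, starting material / %): 10.0: 15, 73; 20.0: 32, 54; 50.0: 48, 20
- amber (time / min: target / %, starting material / %): 0.333: 18, 66; 0.833: 33, 50; 1.50: 33, 43; 2.50: 36, 45

(readings scatter by 2 percentage points)

- given per volume of solution although it is solid: solid reagent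
- the earlier runs were read with a standard deviation of 2 percentage points
- at the start none of the solid reagent is in solution
- partner is what solid reagent becomes in solution

- target at 2.5 min, in percent of the starting material charged
- concentration of partner in solution at 2.5 min, in percent of saturation

1. I began with one division: solid reagent charged over starting material charged gave 109 %, which I called the allowance, the ceiling on target if each target takes one partner.

2. I then turned the question round: for partner to be the limiting reagent, a run's loss of starting material would have had to reach its allowance, supposing each lost starting material took at most one partner. The amber run had an allowance of 74.3 % and read a loss of 57.0 % by 1.50 min, less than its allowance, yet its target read 33 % then and 36 % at 2.50 min, so I looked for its stall elsewhere.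

3. The red flask read a loss of 80.0 % by 50.0 s, which on the same supposition left a reserve of solid reagent and partner of about 29.5 % of the charge or more.

4. The amber run's target readings rose by 3 percentage points from 0.833 min to 2.50 min, which on the red charge is 4.4 points, so I added that to the red reading at 50.0 s and committed to 52.4 % of target in the red flask; without a saturation value I put no figure on partner.

5. The forecast stood at 51 % and 95 %, in its words: “With no demand after the stall, partner should approach saturation”.

6. The flask gave 53.6 % of target and 75.2 % of saturation, with solid reagent at 0 % of its charge at 2.50 min. The allowance less target (53.6 %) and isomer of the product (10.7 %) left 45.1 % of the charge as partner, which against saturation at 60.0 % of the charge is 75.2 %.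

    initiator → 2 initiating radical (k = 0.0770 s⁻¹)
    starting material + initiating radical → capped initiator + first chain carrier (k = 1.70 × 10⁵ L mol⁻¹ s⁻¹)
    partner + first chain carrier → target + second chain carrier (k = 30000 L mol⁻¹ s⁻¹)
    starting material + second chain carrier → released group + first chain carrier (k = 7700 L mol⁻¹ s⁻¹)
    transfer agent + first chain carrier → side product + idle radical (kL = 1200 L mol⁻¹ s⁻¹)
    2 idle radical → ended radicals (k = 3.00 × 10⁷ L mol⁻¹ s⁻¹)
    2 first chain carrier → ended chains (k = 4.00 × 10⁶ L mol⁻¹ s⁻¹)
    solid reagent ⇌ partner, rate k8*(cs8 - [partner]) while solid is left; crystals form when [partner] > cs8 (solubility = 0.570 M, k = 0.0480 s⁻¹)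
    target ⇌ isomer of the product (K = 0.200, k = 0.0550 s⁻¹)

7. A second flask, the same as the red flask but charged with 0.26 M of solid reagent, had an allowance of 27.4 %, below the loss read in the red flask, so I expected target and isomer of the product together to end near that ceiling. It gave 22.1 % of target and 4.42 % of isomer of the product, together 26.5 %, with 53.5 % of the starting material left.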